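**Retrosynthetic overview**

1. Target 22 ⇐ 20 by ester hydrolysis and desilylation; 20 ⇐ enone 19 ⇐ cyclohexenol 18 by a C5 oxidation/reduction pair that places the C5 hydroxyl cis to the oxirane.
2. Key disconnection: the heptenyl–C3 bond and the C4–C5 ring bond are made in one operation, a Pd(0)-catalysed anti-selective alkenylative cyclisation of the acyclic epoxy ynal 15 with (E)-hept-1-enylboronic acid 16. The enabling feature is the tetrasubstituted C3=C4 double bond of the cyclohexene ring (C3 carries the heptenyl group, C4 the CH2OH group) next to the C5 carbinol: a 2,3-disubstituted cyclohex-2-en-1-ol, which maps onto an internal alkyne plus an aldehyde.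
3. 15 ⇐ (Z)-allylic propargylic alcohol 11 by hydroxyl-directed epoxidation; the single reagent-controlled carbinol centre (future C2) sets both oxirane carbons, including quaternary C1.
4. 11 ⇐ Z-enal 6 + alkyne 7; 6 ⇐ Stille allylation of stannane 3 with bromide 4; 3 ⇐ syn-hydrostannation of but-2-yne-1,4-diol 1, which fixes the alkene geometry that becomes the cis-fused oxirane.
5. Ring order: oxirane first (step 8), then the cyclohexene (step 12).

Key step: step 12

Remark: compounds 4, 7 and 16 are taken as commercial. Ring atoms are numbered as in 7-oxabicyclo[4.1.0]hept-3-ene: C1 quaternary oxirane carbon, C2 the carbinol next to it, C3 heptenyl-bearing, C4 CH2OH-bearing, C5 the second carbinol, C6 the oxirane CH. TBS = tert-butyldimethylsilyl, TBDPS = tert-butyldiphenylsilyl.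

**Step 1**
Reactants: 1 but-2-yne-1,4-diol
Product: 2 (2E)-2-(tributylstannyl)but-2-ene-1,4-diol
Conditions: Bu3SnH, PdCl2(PPh3)2 (1 mol %), THF, rt
Reagents that add atoms: tributyltin hydride, CCCC[SnH](CCCC)CCCC
Why: Pd-catalysed syn-hydrostannation of a symmetrical alkyne has no regiochemical issue and places H and Sn cis, so the two CH2OH groups end up cis.

**Step 2**
Reactants: 2 (2E)-2-(tributylstannyl)but-2-ene-1,4-diol
Product: 3 (2E)-4-(TBS-oxy)-2-(tributylstannyl)but-2-en-1-ol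
Conditions: TBSCl (1.0 equiv), imidazole, CH2Cl2, −20 °C
Reagents that add atoms: tert-butyldimethylsilyl chloride, CC(C)(C)[Si](C)(C)Cl
Why: Sterically controlled monosilylation should select the hydroxyl remote from the Bu3Sn group over the one on the tin-bearing carbon.

**Step 3**
Reactants: 3 (2E)-4-(TBS-oxy)-2-(tributylstannyl)but-2-en-1-ol; 4 methyl (2E)-4-bromo-2-methylbut-2-enoate
Product: 5 methyl (2E,5Z)-7-(TBS-oxy)-5-(hydroxymethyl)-2-methylhepta-2,5-dienoate
Conditions: Pd2(dba)3 (2.5 mol %), AsPh3 (10 mol %), CuI (10 mol %), DMF, 40 °C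
Reagents that add atoms: none
Why: Stille alkenyl–allyl coupling proceeds with retention at the alkenylstannane and bond formation at the unsubstituted terminus of the π-allyl unit, giving the skipped diene with both alkene geometries intact.

**Step 4**
Reactants: 5 methyl (2E,5Z)-7-(TBS-oxy)-5-(hydroxymethyl)-2-methylhepta-2,5-dienoate
Product: 6 methyl (2E,5Z)-7-(TBS-oxy)-5-formyl-2-methylhepta-2,5-dienoate
Conditions: activated MnO2, CH2Cl2, rt; used crude
Reagents that add atoms: none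
Why: Neutral MnO2 oxidation of the primary allylic alcohol should give the Z-enal without acid- or base-induced Z/E isomerisation.

**Step 5**
Reactants: 6 methyl (2E,5Z)-7-(TBS-oxy)-5-formyl-2-methylhepta-2,5-dienoate; 7 tert-butyl(diphenyl)(prop-2-yn-1-yloxy)silane
Product: 9 methyl (2E,5Z)-5-[4-(TBDPS-oxy)-1-hydroxybut-2-yn-1-yl]-7-(TBS-oxy)-2-methylhepta-2,5-dienoate (racemic), via lithium acetylide 8 (not isolated)
Conditions: 7, n-BuLi, THF, −78 °C; then 6, −78 °C; aq NH4Cl
Reagents that add atoms: none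
Why: 1,2-Addition of a lithium acetylide to the aldehyde at −78 °C is much faster than attack on the hindered conjugated ester.

**Step 6**
Reactants: 9 racemic propargylic alcohol
Product: 10 methyl (2E,5Z)-5-[4-(TBDPS-oxy)but-2-ynoyl]-7-(TBS-oxy)-2-methylhepta-2,5-dienoate
Conditions: Dess–Martin periodinane, NaHCO3, CH2Cl2, 0 °C
Reagents that add atoms: none
Why: Buffered Dess–Martin oxidation of the doubly activated secondary alcohol gives the alkenyl alkynyl ketone without touching silyl ethers or ester.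

**Step 7**
Reactants: 10 enynone
Product: 11 methyl (2E,5Z)-5-[(1S)-4-(TBDPS-oxy)-1-hydroxybut-2-yn-1-yl]-7-(TBS-oxy)-2-methylhepta-2,5-dienoate
Conditions: (S)-Me-CBS (0.3 equiv), BH3·SMe2, THF, −30 °C; MeOH quench
Reagents that add atoms: none
Why: In the Corey–Bakshi–Shibata reduction the alkynyl group acts as the small and the α-branched alkenyl group as the large substituent, so the (S)-catalyst should deliver hydride to give the (1S)-carbinol.

**Step 8**
Reactants: 11 (1S)-allylic propargylic alcohol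
Product: 12 methyl (2E)-4-[(2S,3R)-3-(TBS-oxymethyl)-2-[(1R)-4-(TBDPS-oxy)-1-hydroxybut-2-yn-1-yl]oxiran-2-yl]-2-methylbut-2-enoate
Conditions: mCPBA, NaHCO3, CH2Cl2, 0 °C
Reagents that add atoms: meta-chloroperoxybenzoic acid, OOC(=O)c1cccc(Cl)c1
Why: Hydroxyl-directed peracid epoxidation of the electron-richest alkene, with A1,3 strain against the cis CH2OTBS group holding the carbinol hydrogen in the alkene plane, should give the threo epoxy alcohol and so set both oxirane carbons, including the quaternary one, from the carbinol centre.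

**Step 9**
Reactants: 12 epoxy alcohol
Product: 13 methyl (2E)-4-[(2R,3R)-2-[(1R)-1-(TBS-oxy)-4-(TBDPS-oxy)but-2-yn-1-yl]-3-(TBS-oxymethyl)oxiran-2-yl]-2-methylbut-2-enoate
Conditions: TBSOTf, 2,6-lutidine, CH2Cl2, −78 °C
Reagents that add atoms: tert-butyldimethylsilyl triflate, CC(C)(C)[Si](C)(C)OS(=O)(=O)C(F)(F)F
Why: Silyl triflate silylation protects the hindered secondary hydroxyl under buffered conditions that the oxirane tolerates.

**Step 10**
Reactants: 13 tris-silyl ether
Product: 14 methyl (2E)-4-[(2R,3R)-2-[(1R)-1-(TBS-oxy)-4-(TBDPS-oxy)but-2-yn-1-yl]-3-(hydroxymethyl)oxiran-2-yl]-2-methylbut-2-enoate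
Conditions: HF·pyridine, pyridine, THF, 0 °C
Reagents that add atoms: none
Why: Buffered fluoride cleaves the primary TBS ether much faster than the hindered secondary TBS ether or the primary TBDPS ether.

**Step 11**
Reactants: 14 epoxy alcohol
Product: 15 methyl (2E)-4-[(2R,3S)-2-[(1R)-1-(TBS-oxy)-4-(TBDPS-oxy)but-2-yn-1-yl]-3-formyloxiran-2-yl]-2-methylbut-2-enoate
Conditions: Dess–Martin periodinane, NaHCO3, CH2Cl2, 0 °C
Reagents that add atoms: none
Why: Buffered Dess–Martin oxidation converts the 2,3-epoxy alcohol into the epoxy aldehyde without opening the oxirane.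

**Step 12**
Reactants: 15 epoxy ynal; 16 (E)-hept-1-en-1-ylboronic acid
Product: 18 methyl (2E)-4-[(1R,2R,5S,6R)-2-(TBS-oxy)-4-(TBDPS-oxymethyl)-3-[(1E)-hept-1-en-1-yl]-5-hydroxy-7-oxabicyclo[4.1.0]hept-3-en-1-yl]-2-methylbut-2-enoate, via alkenylpalladium(II) methoxide 17 (not isolated)
Conditions: Pd(PPh3)4 (5 mol %), 16 (1.5 equiv), MeOH, 65 °C
Reagents that add atoms: none
Why: Pd(0) binds the alkyne and the electron-rich η2-complex attacks the methanol-activated aldehyde through the CH2OSi-bearing alkyne carbon on the face opposite to palladium (anti-Wacker-type oxidative addition), giving alkenylpalladium(II) methoxide 17, which transmetalates with 16 and reductively eliminates with retention of the E-alkenyl geometry to forge the heptenyl–C3 bond. The closest known reaction type is the Pd(0)/phosphine-catalysed trans-selective alkylative cyclisation of 5-alkynals with aryl- and alkenylboronic acids to 2,3-disubstituted cyclohex-2-en-1-ols. The carbocycle closes in the 6-endo-dig mode (C4–C5 bond), the only mode in which the tether and the new C–C bond end up cis on the alkene after backside attack, so both alkyne carbons become the ring C3=C4 unit. The one new stereocentre, the C5 carbinol, is controlled by the adjacent oxirane carbon C6: a dipole-minimised arrangement with the carbonyl oxygen anti to the oxirane C–O bond should favour the 5S epimer drawn (OH trans to the oxirane oxygen), but the route does not rely on this because both epimers converge in step 13. The step needs anti rather than syn carbometalation and capture by the aldehyde rather than the enoate: the three-atom tether of the 5-alkynal secures the first and the much higher electrophilicity of the epoxy aldehyde over the α-methyl enoate the second.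

**Step 13**
Reactants: 18 cyclohexenol (either C5 epimer)
Product: 19 methyl (2E)-4-[(1R,2R,6S)-2-(TBS-oxy)-4-(TBDPS-oxymethyl)-3-[(1E)-hept-1-en-1-yl]-5-oxo-7-oxabicyclo[4.1.0]hept-3-en-1-yl]-2-methylbut-2-enoate
Conditions: Dess–Martin periodinane, NaHCO3, CH2Cl2, 0 °C
Reagents that add atoms: none
Why: Dess–Martin oxidation of the only free hydroxyl, an allylic alcohol, gives the epoxy dienone and removes the uncontrolled C5 centre.

**Step 14**
Reactants: 19 epoxy dienone
Product: 20 methyl (2E)-4-[(1R,2R,5R,6R)-2-(TBS-oxy)-4-(TBDPS-oxymethyl)-3-[(1E)-hept-1-en-1-yl]-5-hydroxy-7-oxabicyclo[4.1.0]hept-3-en-1-yl]-2-methylbut-2-enoate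
Conditions: NaBH4, CeCl3·7H2O, MeOH, −78 °C
Reagents that add atoms: none
Why: Luche 1,2-reduction should deliver hydride anti to the adjacent oxirane C–O bond, the usual course for 2,3-epoxycyclohexenones, placing the C5 hydroxyl cis to the oxirane oxygen.

**Step 15**
Reactants: 20 methyl ester
Product: 21 (2E)-4-[(1R,2R,5R,6R)-2-(TBS-oxy)-4-(TBDPS-oxymethyl)-3-[(1E)-hept-1-en-1-yl]-5-hydroxy-7-oxabicyclo[4.1.0]hept-3-en-1-yl]-2-methylbut-2-enoic acid
Conditions: LiOH·H2O, THF/MeOH/H2O, 0 °C to rt; then cold dilute HCl to pH 4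
Reagents that add atoms: lithium hydroxide, [Li+].[OH-]
Why: Saponification is run while the C2 oxygen is still silylated, so no alkoxide trans to the oxirane can form and epoxide migration is excluded; the free C5 hydroxyl is cis and cannot open the oxirane.

**Step 16**
Reactants: 21 bis-silyl acid
Product: 22 (2E)-4-[(1S,2R,5R,6R)-3-[(1E)-hept-1-en-1-yl]-2,5-dihydroxy-4-(hydroxymethyl)-7-oxabicyclo[4.1.0]hept-3-en-1-yl]-2-methylbut-2-enoic acid (target)
Conditions: TBAF, AcOH (1:1), THF, 0 °C to rt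
Reagents that add atoms: none
Why: Acetic-acid-buffered fluoride desilylation removes the TBS and TBDPS ethers under near-neutral conditions that the epoxy diol and the dienyl carbinol should tolerate.

**Compound list**

1 | but-2-yne-1,4-diol | OCC#CCO | starting material
2 | (2E)-2-(tributylstannyl)but-2-ene-1,4-diol | OC/C=C(\CO)[Sn](CCCC)(CCCC)CCCC | intermediate
3 | (2E)-4-(TBS-oxy)-2-(tributylstannyl)but-2-en-1-ol | CC(C)(C)[Si](C)(C)OC/C=C(\CO)[Sn](CCCC)(CCCC)CCCC | intermediate
4 | methyl (2E)-4-bromo-2-methylbut-2-enoate | COC(=O)/C(C)=C/CBr | starting material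
5 | methyl (2E,5Z)-7-(TBS-oxy)-5-(hydroxymethyl)-2-methylhepta-2,5-dienoate | COC(=O)/C(C)=C/C/C(CO)=C/CO[Si](C)(C)C(C)(C)C | intermediate
6 | methyl (2E,5Z)-7-(TBS-oxy)-5-formyl-2-methylhepta-2,5-dienoate | COC(=O)/C(C)=C/C/C(C=O)=C/CO[Si](C)(C)C(C)(C)C | intermediate
7 | tert-butyl(diphenyl)(prop-2-yn-1-yloxy)silane | C#CCO[Si](c1ccccc1)(c1ccccc1)C(C)(C)C | starting material
8 | [3-(TBDPS-oxy)prop-1-yn-1-yl]lithium | [Li]C#CCO[Si](c1ccccc1)(c1ccccc1)C(C)(C)C | intermediate
9 | methyl (2E,5Z)-5-[4-(TBDPS-oxy)-1-hydroxybut-2-yn-1-yl]-7-(TBS-oxy)-2-methylhepta-2,5-dienoate, racemic | COC(=O)/C(C)=C/C/C(=C/CO[Si](C)(C)C(C)(C)C)C(O)C#CCO[Si](c1ccccc1)(c1ccccc1)C(C)(C)C | intermediate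
10 | methyl (2E,5Z)-5-[4-(TBDPS-oxy)but-2-ynoyl]-7-(TBS-oxy)-2-methylhepta-2,5-dienoate | COC(=O)/C(C)=C/C/C(=C/CO[Si](C)(C)C(C)(C)C)C(=O)C#CCO[Si](c1ccccc1)(c1ccccc1)C(C)(C)C | intermediate
11 | methyl (2E,5Z)-5-[(1S)-4-(TBDPS-oxy)-1-hydroxybut-2-yn-1-yl]-7-(TBS-oxy)-2-methylhepta-2,5-dienoate | COC(=O)/C(C)=C/C/C(=C/CO[Si](C)(C)C(C)(C)C)[C@H](O)C#CCO[Si](c1ccccc1)(c1ccccc1)C(C)(C)C | intermediate
12 | methyl (2E)-4-[(2S,3R)-3-(TBS-oxymethyl)-2-[(1R)-4-(TBDPS-oxy)-1-hydroxybut-2-yn-1-yl]oxiran-2-yl]-2-methylbut-2-enoate | CC(C)(C)[Si](C)(C)OC[C@H]1O[C@@]1(C/C=C(\C)C(=O)OC)[C@H](O)C#CCO[Si](c2ccccc2)(c2ccccc2)C(C)(C)C | intermediate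
13 | methyl (2E)-4-[(2R,3R)-2-[(1R)-1-(TBS-oxy)-4-(TBDPS-oxy)but-2-yn-1-yl]-3-(TBS-oxymethyl)oxiran-2-yl]-2-methylbut-2-enoate | CC(C)(C)[Si](C)(C)OC[C@H]1O[C@@]1(C/C=C(\C)C(=O)OC)[C@H](O[Si](C)(C)C(C)(C)C)C#CCO[Si](c2ccccc2)(c2ccccc2)C(C)(C)C | intermediate
14 | methyl (2E)-4-[(2R,3R)-2-[(1R)-1-(TBS-oxy)-4-(TBDPS-oxy)but-2-yn-1-yl]-3-(hydroxymethyl)oxiran-2-yl]-2-methylbut-2-enoate | OC[C@H]1O[C@@]1(C/C=C(\C)C(=O)OC)[C@H](O[Si](C)(C)C(C)(C)C)C#CCO[Si](c2ccccc2)(c2ccccc2)C(C)(C)C | intermediate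
15 | methyl (2E)-4-[(2R,3S)-2-[(1R)-1-(TBS-oxy)-4-(TBDPS-oxy)but-2-yn-1-yl]-3-formyloxiran-2-yl]-2-methylbut-2-enoate | O=C[C@H]1O[C@@]1(C/C=C(\C)C(=O)OC)[C@H](O[Si](C)(C)C(C)(C)C)C#CCO[Si](c2ccccc2)(c2ccccc2)C(C)(C)C | intermediate
16 | (E)-hept-1-en-1-ylboronic acid | CCCCC/C=C/B(O)O | starting material
17 | alkenylpalladium(II) methoxide from anti attack of the alkyne on the aldehyde (C3–Pd, phosphine ligands not drawn) | CO[Pd]C1=C(CO[Si](c2ccccc2)(c2ccccc2)C(C)(C)C)[C@H](O)[C@H]2O[C@@]2(C/C=C(\C)C(=O)OC)[C@@H]1O[Si](C)(C)C(C)(C)C | intermediate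
18 | methyl (2E)-4-[(1R,2R,5S,6R)-2-(TBS-oxy)-4-(TBDPS-oxymethyl)-3-[(1E)-hept-1-en-1-yl]-5-hydroxy-7-oxabicyclo[4.1.0]hept-3-en-1-yl]-2-methylbut-2-enoate | CCCCC/C=C/C1=C(CO[Si](c2ccccc2)(c2ccccc2)C(C)(C)C)[C@H](O)[C@H]2O[C@@]2(C/C=C(\C)C(=O)OC)[C@@H]1O[Si](C)(C)C(C)(C)C | intermediate
19 | methyl (2E)-4-[(1R,2R,6S)-2-(TBS-oxy)-4-(TBDPS-oxymethyl)-3-[(1E)-hept-1-en-1-yl]-5-oxo-7-oxabicyclo[4.1.0]hept-3-en-1-yl]-2-methylbut-2-enoate | CCCCC/C=C/C1=C(CO[Si](c2ccccc2)(c2ccccc2)C(C)(C)C)C(=O)[C@H]2O[C@@]2(C/C=C(\C)C(=O)OC)[C@@H]1O[Si](C)(C)C(C)(C)C | intermediate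
20 | methyl (2E)-4-[(1R,2R,5R,6R)-2-(TBS-oxy)-4-(TBDPS-oxymethyl)-3-[(1E)-hept-1-en-1-yl]-5-hydroxy-7-oxabicyclo[4.1.0]hept-3-en-1-yl]-2-methylbut-2-enoate | CCCCC/C=C/C1=C(CO[Si](c2ccccc2)(c2ccccc2)C(C)(C)C)[C@@H](O)[C@H]2O[C@@]2(C/C=C(\C)C(=O)OC)[C@@H]1O[Si](C)(C)C(C)(C)C | intermediate
21 | (2E)-4-[(1R,2R,5R,6R)-2-(TBS-oxy)-4-(TBDPS-oxymethyl)-3-[(1E)-hept-1-en-1-yl]-5-hydroxy-7-oxabicyclo[4.1.0]hept-3-en-1-yl]-2-methylbut-2-enoic acid | CCCCC/C=C/C1=C(CO[Si](c2ccccc2)(c2ccccc2)C(C)(C)C)[C@@H](O)[C@H]2O[C@@]2(C/C=C(\C)C(=O)O)[C@@H]1O[Si](C)(C)C(C)(C)C | intermediate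
22 | (2E)-4-[(1S,2R,5R,6R)-3-[(1E)-hept-1-en-1-yl]-2,5-dihydroxy-4-(hydroxymethyl)-7-oxabicyclo[4.1.0]hept-3-en-1-yl]-2-methylbut-2-enoic acid | CCCCC/C=C/C1=C(CO)[C@@H](O)[C@H]2O[C@@]2(C/C=C(\C)C(=O)O)[C@@H]1O | target

**Totals**

Total step count: 16. Longest linear sequence: 16 steps (from 1; compounds 4, 7 and 16 enter as purchased reagents).

**Steps most likely to fail**

Step 12. Pd(0) may open or isomerise the α,β-epoxy aldehyde before cyclisation, or alkenyl transfer may lose out to protodeboronation or syn-hydroalkenylation of the alkyne, so that ring closure and coupling are no longer linked. The fallback sets out from 15 and reverses the order of events: a Ni(II)-catalysed anti-alkenylative cyclisation with 16 (Ni(OAc)2·4H2O, a phosphinooxazoline ligand, trifluoroethanol/dioxane, 60 °C). Here the alkenylnickel species first adds syn across the alkyne (heptenyl to C3), the resulting alkenylnickel isomerises reversibly between E and Z forms, and only the Z form can add to the aldehyde. No low-valent metal able to insert into the oxirane is present. The sequence comes back at 18 (either C5 epimer; both are oxidised in step 13).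

Step 8. The slim alkynyl group may exert too little allylic strain, so that facial discrimination in the directed epoxidation erodes. The fallback sets out from 11 and moves stereocontrol from the substrate to the reagent: silylation of the carbinol (TBSOTf, 2,6-lutidine) gives the bis-TBS ether F1, selective cleavage of the primary allylic TBS ether (HF·pyridine, pyridine, THF, 0 °C) gives the primary allylic alcohol F2, and Sharpless asymmetric epoxidation (Ti(OiPr)4, D-(−)-diethyl tartrate, t-BuOOH, 4 Å sieves, CH2Cl2, −20 °C) then delivers oxygen to the required face under control of the tartrate. It comes back at 14, bypassing 12 and 13.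

Step 14. Hydride delivery may lose facial selectivity because the face anti to the oxirane also carries the C1 side chain and the C2 silyloxy group. The fallback sets out from 18, the 5S alcohol formed in step 12 (or recovered from step 14), and inverts C5 instead of reducing a ketone: Mitsunobu reaction with 4-nitrobenzoic acid (PPh3, DIAD, toluene, 0 °C) gives the inverted 4-nitrobenzoate F3, and methanolysis (K2CO3, MeOH, 0 °C) leaves the side-chain methyl ester unchanged. It comes back at 20.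

**Further compounds**

F0 | step 12 | none | none
F1 | step 8 | methyl (2E,5Z)-5-[(1S)-1-(TBS-oxy)-4-(TBDPS-oxy)but-2-yn-1-yl]-7-(TBS-oxy)-2-methylhepta-2,5-dienoate | COC(=O)/C(C)=C/C/C(=C/CO[Si](C)(C)C(C)(C)C)[C@H](O[Si](C)(C)C(C)(C)C)C#CCO[Si](c1ccccc1)(c1ccccc1)C(C)(C)C
F2 | step 8 | methyl (2E,5Z)-5-[(1S)-1-(TBS-oxy)-4-(TBDPS-oxy)but-2-yn-1-yl]-7-hydroxy-2-methylhepta-2,5-dienoate | COC(=O)/C(C)=C/C/C(=C/CO)[C@H](O[Si](C)(C)C(C)(C)C)C#CCO[Si](c1ccccc1)(c1ccccc1)C(C)(C)C
F3 | step 14 | methyl (2E)-4-[(1R,2R,5R,6R)-2-(TBS-oxy)-4-(TBDPS-oxymethyl)-3-[(1E)-hept-1-en-1-yl]-5-(4-nitrobenzoyloxy)-7-oxabicyclo[4.1.0]hept-3-en-1-yl]-2-methylbut-2-enoate | CCCCC/C=C/C1=C(CO[Si](c2ccccc2)(c2ccccc2)C(C)(C)C)[C@@H](OC(=O)c2ccc(cc2)[N+](=O)[O-])[C@H]2O[C@@]2(C/C=C(\C)C(=O)OC)[C@@H]1O[Si](C)(C)C(C)(C)C
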